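**Retrosynthetic overview**
1. Target 19 ⇐ hydrogenolysis of the benzyl-type protected dimer 18 ⇐ C4(upper)–C8(lower) Friedel–Crafts coupling of the C4-cation precursor 16 with the C4-acetate unit 17.
2. 16 and 17 both come from one protected (−)-epicatechin 15: DDQ etherification of C4–H, then trapping of the C4 cation with a silyl ketene acetal (3,4-trans).
3. 15 ⇐ racemic flavan-3-one 14 by a dynamic-kinetic asymmetric transfer hydrogenation that sets C2 and C3 (cis).
4. 14 ⇐ ring expansion of the 2-aryl-benzofuran-3(2H)-one 12 (CH2 insertion with 1,2-aryl shift); 12 ⇐ Friedel–Crafts acylation of acid 10.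
5. 10 ⇐ phenol 4 (from resorcinol) + mandelate 8 (from catechol and glyoxylic acid). Ring order: A and B rings bought, furanone ring, its expansion to the pyran C ring, then union of two C4-functionalised units.

Assumption: Bn = benzyl and MBn = 4-methylbenzyl are protecting groups, all removed in the last step; compounds 7–14 are racemic; all named reagents are purchased.

**Step 1**
Reactants: 1 resorcinol
Product: 2 1,3-bis[(4-methylbenzyl)oxy]benzene
Conditions: 4-MeC6H4CH2Br (2.2 equiv), K2CO3, DMF, 60 °C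
Reagents that add atoms: 4-methylbenzyl bromide, Cc1ccc(CBr)cc1
Why: Williamson O-alkylation; MBn is used instead of Bn because every ring C–H of MBn is ortho to a substituent and so should stay untouched in the next C–H borylation, while it is still cleaved by hydrogenolysis.

**Step 2**
Reactants: 2 1,3-bis[(4-methylbenzyl)oxy]benzene
Product: 4 3,5-bis[(4-methylbenzyl)oxy]phenol, via aryl pinacol boronate 3 (not isolated)
Conditions: [Ir(OMe)(cod)]2 (1.5 mol%), dtbpy (3 mol%), HBpin (1.5 equiv), THF, 80 °C; then Oxone, acetone/H2O, 25 °C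
Reagents that add atoms: pinacolborane, CC1(C)OBOC1(C)C (boryl group only in intermediate 3); potassium peroxymonosulfate (Oxone), [K+].[O-]S(=O)(=O)OO (the phenol O)
Why: Sterically controlled Ir-catalysed aromatic C–H borylation reaches only C5, the one C–H without an ortho substituent, and one-pot ipso-oxidation of C–B gives the phloroglucinol-type phenol.

**Step 3**
Reactants: 5 catechol; 6 glyoxylic acid
Product: 7 rac-3,4-dihydroxymandelic acid
Conditions: NaOH (aq), N2, 0 → 25 °C; then HCl to pH 2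
Reagents that add atoms: none
Why: Base-mediated aromatic hydroxyalkylation of catecholate by glyoxylate para to a phenoxide (the industrial mandelic-acid route to protocatechuic aldehyde); the new centre needs no control because it is racemised and reset in step 9.

**Step 4**
Reactants: 7 rac-3,4-dihydroxymandelic acid
Product: 8 benzyl rac-2-[3,4-bis(benzyloxy)phenyl]-2-hydroxyacetate
Conditions: BnBr (3.3 equiv), K2CO3, DMF, 25 → 50 °C
Reagents that add atoms: benzyl bromide, BrCc1ccccc1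
Why: Williamson and carboxylate alkylation; K2CO3 benzylates both phenols and the acid but leaves the secondary alcohol free.

**Step 5**
Reactants: 4 3,5-bis[(4-methylbenzyl)oxy]phenol; 8 benzyl rac-2-[3,4-bis(benzyloxy)phenyl]-2-hydroxyacetate
Product: 9 benzyl rac-2-{3,5-bis[(4-methylbenzyl)oxy]phenoxy}-2-[3,4-bis(benzyloxy)phenyl]acetate
Conditions: PPh3, DIAD, THF, 0 → 25 °C
Reagents that add atoms: none
Why: Mitsunobu etherification of an α-hydroxy ester with a phenol forms the future O1–C2 bond under neutral conditions that disfavour C-alkylation of the electron-rich ring.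

**Step 6**
Reactants: 9 benzyl rac-2-{3,5-bis[(4-methylbenzyl)oxy]phenoxy}-2-[3,4-bis(benzyloxy)phenyl]acetate
Product: 10 rac-2-{3,5-bis[(4-methylbenzyl)oxy]phenoxy}-2-[3,4-bis(benzyloxy)phenyl]acetic acid
Conditions: LiOH·H2O (3 equiv), THF/H2O 3:1, 25 °C; then 1 M HCl
Reagents that add atoms: lithium hydroxide, [Li+].[OH-]
Why: Ester saponification; the benzylic aryl ethers are inert to hydroxide.

**Step 7**
Reactants: 10 rac-2-{3,5-bis[(4-methylbenzyl)oxy]phenoxy}-2-[3,4-bis(benzyloxy)phenyl]acetic acid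
Product: 12 rac-2-[3,4-bis(benzyloxy)phenyl]-4,6-bis[(4-methylbenzyl)oxy]benzofuran-3(2H)-one, via mixed trifluoroacetic anhydride 11 (not isolated)
Conditions: TFAA (1.5 equiv), CH2Cl2, 0 → 25 °C; aq. NaHCO3; used at once under Ar
Reagents that add atoms: trifluoroacetic anhydride, O=C(OC(=O)C(F)(F)F)C(F)(F)F (its CF3CO group sits only in intermediate 11)
Why: Intramolecular Friedel–Crafts acylation through the mixed anhydride closes the furanone at the doubly activated ortho position (both ortho positions give the same product).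

**Step 8**
Reactants: 12 rac-2-[3,4-bis(benzyloxy)phenyl]-4,6-bis[(4-methylbenzyl)oxy]benzofuran-3(2H)-one
Product: 14 rac-2-[3,4-bis(benzyloxy)phenyl]-5,7-bis[(4-methylbenzyl)oxy]chroman-3-one, via C4-silyl ketone 13 (not isolated)
Conditions: TMSCHN2 (1.5 equiv), Sc(OTf)3 (10 mol%), CH2Cl2, −20 → 0 °C; then 1 M HCl, THF
Reagents that add atoms: (trimethylsilyl)diazomethane, C[Si](C)(C)C=[N+]=[N-] (its CH carbon becomes C4; the silyl group stays only in intermediate 13)
Why: Lewis-acid-promoted diazoalkane homologation (Tiffeneau–Demjanov-type ring expansion, as in 1-indanone → 2-tetralone): the diazo carbon adds to C3=O and the electron-rich aryl carbon C3a migrates (1,2-shift) with loss of N2 in preference to the O-substituted C2, while the C4-silyl group blocks a second insertion and is lost on acidic work-up.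

**Step 9**
Reactants: 14 rac-2-[3,4-bis(benzyloxy)phenyl]-5,7-bis[(4-methylbenzyl)oxy]chroman-3-one
Product: 15 (2R,3R)-2-[3,4-bis(benzyloxy)phenyl]-5,7-bis[(4-methylbenzyl)oxy]chroman-3-ol
Conditions: RuCl(p-cymene)[(R,R)-TsDPEN] (2 mol%), HCO2H/Et3N 1:1, DMF, 40 °C, Ar
Reagents that add atoms: none
Why: Proposed new method: dynamic-kinetic asymmetric transfer hydrogenation of a flavan-3-one, in which C2–H (α to C=O, flanked by O and aryl) enolises under Et3N so the ketone enantiomers interconvert, and the bifunctional Ru–H/N–H catalyst delivers hydride in an outer-sphere six-membered transition state to the face anti to the C2 aryl (2,3-cis) and reduces the (2R)-ketone faster, funnelling the racemate into the (2R,3R)-alcohol; the closest known reaction type is the Noyori–Ikariya transfer hydrogenation with dynamic kinetic resolution of α-aryl cyclic ketones (isoflavanones, 2-aryl tetralones) to cis-alcohols, and the (R,R) antipode is a quadrant-model prediction with the C2 side as the large group, to be swapped for (S,S) if the sense proves opposite.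

**Step 10**
Reactants: 15 (2R,3R)-2-[3,4-bis(benzyloxy)phenyl]-5,7-bis[(4-methylbenzyl)oxy]chroman-3-ol
Product: 16 (2R,3R,4S)-2-[3,4-bis(benzyloxy)phenyl]-4-(2-ethoxyethoxy)-5,7-bis[(4-methylbenzyl)oxy]chroman-3-ol
Conditions: DDQ (2.0 equiv), EtOCH2CH2OH (5 equiv), CH2Cl2, 25 °C
Reagents that add atoms: 2-ethoxyethanol, CCOCCO
Why: DDQ abstracts hydride from C4 (benzylic to the trioxygenated A ring) and the alcohol traps the cation anti to the axial 3-OH (4β), an oxidative benzylic etherification known for benzyl-protected epicatechin; this centre is ionised again in steps 11 and 12.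

**Step 11**
Reactants: 16 (2R,3R,4S)-2-[3,4-bis(benzyloxy)phenyl]-4-(2-ethoxyethoxy)-5,7-bis[(4-methylbenzyl)oxy]chroman-3-ol
Product: 17 benzyl 2-{(2R,3R,4S)-2-[3,4-bis(benzyloxy)phenyl]-3-hydroxy-5,7-bis[(4-methylbenzyl)oxy]chroman-4-yl}acetate
Conditions: BnOAc, LDA, THF, −78 °C; TMSCl (silyl ketene acetal, used crude, 3 equiv); then 16, TMSOTf (0.2 equiv), CH2Cl2, −78 → −40 °C; aq. citric acid
Reagents that add atoms: benzyl acetate, CC(=O)OCc1ccccc1 (delivered as its trimethylsilyl ketene acetal C=C(OCc1ccccc1)O[Si](C)(C)C)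
Why: Mukaiyama-type alkylation: TMSOTf ionises the C4 ether and the silyl ketene acetal attacks the C4 cation anti to the axial 3-OH, setting C4 as 4β (4S, 3,4-trans).

**Step 12**
Reactants: 16 (2R,3R,4S)-2-[3,4-bis(benzyloxy)phenyl]-4-(2-ethoxyethoxy)-5,7-bis[(4-methylbenzyl)oxy]chroman-3-ol; 17 benzyl 2-{(2R,3R,4S)-2-[3,4-bis(benzyloxy)phenyl]-3-hydroxy-5,7-bis[(4-methylbenzyl)oxy]chroman-4-yl}acetate
Product: 18 benzyl 2-{(2R,3R,4S)-2-[3,4-bis(benzyloxy)phenyl]-8-{(2R,3R,4R)-2-[3,4-bis(benzyloxy)phenyl]-3-hydroxy-5,7-bis[(4-methylbenzyl)oxy]chroman-4-yl}-3-hydroxy-5,7-bis[(4-methylbenzyl)oxy]chroman-4-yl}acetate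
Conditions: 17 (3 equiv, excess recovered), 16 (1 equiv), TMSOTf (0.3 equiv), 4 Å MS, CH2Cl2, −78 → −40 °C
Reagents that add atoms: none
Why: Lewis-acid-catalysed Friedel–Crafts interflavan coupling: C8 of excess 17 attacks the C4 cation from 16 anti to its 3-OH, giving the 4β→8 bond (upper C4 R), as in benzyl-protected procyanidin B2 syntheses.

**Step 13**
Reactants: 18 benzyl 2-{(2R,3R,4S)-2-[3,4-bis(benzyloxy)phenyl]-8-{(2R,3R,4R)-2-[3,4-bis(benzyloxy)phenyl]-3-hydroxy-5,7-bis[(4-methylbenzyl)oxy]chroman-4-yl}-3-hydroxy-5,7-bis[(4-methylbenzyl)oxy]chroman-4-yl}acetate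
Product: 19 2-{(2R,3R,4S)-2-(3,4-dihydroxyphenyl)-8-[(2R,3R,4R)-2-(3,4-dihydroxyphenyl)-3,5,7-trihydroxychroman-4-yl]-3,5,7-trihydroxychroman-4-yl}acetic acid
Conditions: H2 (1 atm), 20% Pd(OH)2/C, THF/MeOH/H2O 20:20:1, 25 °C; stopped at full uptake; Sephadex LH-20
Reagents that add atoms: none
Why: Global hydrogenolysis of nine benzylic C–O bonds (four MBn ethers, four Bn ethers, one Bn ester) over Pearlman's catalyst under neutral conditions touches no stereocentre.

**Compound list**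
1 | resorcinol | Oc1cccc(O)c1 | starting material
2 | 1,3-bis[(4-methylbenzyl)oxy]benzene | Cc1ccc(COc2cccc(OCc3ccc(C)cc3)c2)cc1 | intermediate
3 | 2-{3,5-bis[(4-methylbenzyl)oxy]phenyl}-4,4,5,5-tetramethyl-1,3,2-dioxaborolane | Cc1ccc(COc2cc(OCc3ccc(C)cc3)cc(B3OC(C)(C)C(C)(C)O3)c2)cc1 | intermediate
4 | 3,5-bis[(4-methylbenzyl)oxy]phenol | Cc1ccc(COc2cc(O)cc(OCc3ccc(C)cc3)c2)cc1 | intermediate
5 | catechol | Oc1ccccc1O | starting material
6 | glyoxylic acid | O=CC(=O)O | starting material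
7 | rac-3,4-dihydroxymandelic acid | OC(C(=O)O)c1ccc(O)c(O)c1 | intermediate
8 | benzyl rac-2-[3,4-bis(benzyloxy)phenyl]-2-hydroxyacetate | OC(C(=O)OCc1ccccc1)c1ccc(OCc2ccccc2)c(OCc2ccccc2)c1 | intermediate
9 | benzyl rac-2-{3,5-bis[(4-methylbenzyl)oxy]phenoxy}-2-[3,4-bis(benzyloxy)phenyl]acetate | O=C(OCc1ccccc1)C(Oc1cc(OCc2ccc(C)cc2)cc(OCc2ccc(C)cc2)c1)c1ccc(OCc2ccccc2)c(OCc2ccccc2)c1 | intermediate
10 | rac-2-{3,5-bis[(4-methylbenzyl)oxy]phenoxy}-2-[3,4-bis(benzyloxy)phenyl]acetic acid | OC(=O)C(Oc1cc(OCc2ccc(C)cc2)cc(OCc2ccc(C)cc2)c1)c1ccc(OCc2ccccc2)c(OCc2ccccc2)c1 | intermediate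
11 | mixed anhydride of 10 with trifluoroacetic acid | O=C(OC(=O)C(F)(F)F)C(Oc1cc(OCc2ccc(C)cc2)cc(OCc2ccc(C)cc2)c1)c1ccc(OCc2ccccc2)c(OCc2ccccc2)c1 | intermediate
12 | rac-2-[3,4-bis(benzyloxy)phenyl]-4,6-bis[(4-methylbenzyl)oxy]benzofuran-3(2H)-one | O=C1C(c2ccc(OCc3ccccc3)c(OCc3ccccc3)c2)Oc2cc(OCc3ccc(C)cc3)cc(OCc3ccc(C)cc3)c12 | intermediate
13 | rac-2-[3,4-bis(benzyloxy)phenyl]-5,7-bis[(4-methylbenzyl)oxy]-4-(trimethylsilyl)chroman-3-one (diastereomer mixture) | O=C1C(c2ccc(OCc3ccccc3)c(OCc3ccccc3)c2)Oc2cc(OCc3ccc(C)cc3)cc(OCc3ccc(C)cc3)c2C1[Si](C)(C)C | intermediate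
14 | rac-2-[3,4-bis(benzyloxy)phenyl]-5,7-bis[(4-methylbenzyl)oxy]chroman-3-one | O=C1Cc2c(OCc3ccc(C)cc3)cc(OCc3ccc(C)cc3)cc2OC1c1ccc(OCc2ccccc2)c(OCc2ccccc2)c1 | intermediate
15 | (2R,3R)-2-[3,4-bis(benzyloxy)phenyl]-5,7-bis[(4-methylbenzyl)oxy]chroman-3-ol (protected (−)-epicatechin, 2,3-cis) | C1c2c(OCc3ccc(C)cc3)cc(OCc3ccc(C)cc3)cc2O[C@H](c2ccc(OCc3ccccc3)c(OCc3ccccc3)c2)[C@@H]1O | intermediate
16 | (2R,3R,4S)-2-[3,4-bis(benzyloxy)phenyl]-4-(2-ethoxyethoxy)-5,7-bis[(4-methylbenzyl)oxy]chroman-3-ol (4β-ether) | CCOCCO[C@H]1c2c(OCc3ccc(C)cc3)cc(OCc3ccc(C)cc3)cc2O[C@H](c2ccc(OCc3ccccc3)c(OCc3ccccc3)c2)[C@@H]1O | intermediate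
17 | benzyl 2-{(2R,3R,4S)-2-[3,4-bis(benzyloxy)phenyl]-3-hydroxy-5,7-bis[(4-methylbenzyl)oxy]chroman-4-yl}acetate | O=C(OCc1ccccc1)C[C@H]1c2c(OCc3ccc(C)cc3)cc(OCc3ccc(C)cc3)cc2O[C@H](c2ccc(OCc3ccccc3)c(OCc3ccccc3)c2)[C@@H]1O | intermediate
18 | benzyl 2-{(2R,3R,4S)-2-[3,4-bis(benzyloxy)phenyl]-8-{(2R,3R,4R)-2-[3,4-bis(benzyloxy)phenyl]-3-hydroxy-5,7-bis[(4-methylbenzyl)oxy]chroman-4-yl}-3-hydroxy-5,7-bis[(4-methylbenzyl)oxy]chroman-4-yl}acetate | O=C(OCc1ccccc1)C[C@H]1c2c(OCc3ccc(C)cc3)cc(OCc3ccc(C)cc3)c([C@H]3c4c(OCc5ccc(C)cc5)cc(OCc5ccc(C)cc5)cc4O[C@H](c4ccc(OCc5ccccc5)c(OCc5ccccc5)c4)[C@@H]3O)c2O[C@H](c2ccc(OCc3ccccc3)c(OCc3ccccc3)c2)[C@@H]1O | intermediate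
19 | 2-{(2R,3R,4S)-2-(3,4-dihydroxyphenyl)-8-[(2R,3R,4R)-2-(3,4-dihydroxyphenyl)-3,5,7-trihydroxychroman-4-yl]-3,5,7-trihydroxychroman-4-yl}acetic acid (epicatechin-(4β→8)-4β-carboxymethylepicatechin) | O=C(O)C[C@H]1c2c(O)cc(O)c([C@H]3c4c(O)cc(O)cc4O[C@H](c4ccc(O)c(O)c4)[C@@H]3O)c2O[C@H](c2ccc(O)c(O)c2)[C@@H]1O | target

**Step count**
Total: 13 steps. Longest linear sequence: 11 steps (1, 2, 5–13; the catechol branch 3, 4, 5–13 is equally long).

**Three steps most likely to fail**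

Step 8 (ring expansion). The C3 ketone of 12 is a deactivated vinylogous carbonate that enolises easily, so slow addition, O-alkylation of the enol or migration of C2 instead of the aryl carbon are possible. The fallback builds the pyranone ring by carbenoid insertion instead of by expanding the furanone; it sets out from 10 and comes back at 14. Acid 10 is treated with oxalyl chloride and catalytic DMF to give rac-2-{3,5-bis[(4-methylbenzyl)oxy]phenoxy}-2-[3,4-bis(benzyloxy)phenyl]acetyl chloride F1. TMSCHN2 and Et3N in THF/MeCN at 0 °C convert it to the α-diazoketone rac-3-{3,5-bis[(4-methylbenzyl)oxy]phenoxy}-3-[3,4-bis(benzyloxy)phenyl]-1-diazopropan-2-one F2. Rh2(OAc)4 (1 mol%) in CH2Cl2 then inserts the carbenoid into the ortho C–H of the aryl ether, the known route from aryloxy diazoketones to chroman-3-ones, and gives 14.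

Step 9 (the proposed new step). Racemisation at C2 may be too slow relative to reduction, or the catalyst may give poor enantio- or cis-selectivity on this dialkyl-type ketone. The fallback uses known substrate-controlled reduction plus resolution; it sets out from 14 and comes back at 15. L-Selectride in THF at −78 °C reduces benzyl-protected flavan-3-ones from the face anti to the C2 aryl, giving the 2,3-cis racemate, that is 15 together with its enantiomer (2S,3S)-2-[3,4-bis(benzyloxy)phenyl]-5,7-bis[(4-methylbenzyl)oxy]chroman-3-ol F3. Preparative chiral SFC separates the two. F3 is recycled by Dess–Martin oxidation back to 14, which racemises with Et3N.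

Step 12 (interflavan coupling). Electrophile 16 can alkylate itself or the product, giving oligomers, and some 4→6 isomer may form. The fallback caps C8 of the electrophile with bromine so it cannot act as a nucleophile, allowing near-equimolar coupling; it sets out from 15 and comes back at 19. NBS in CH2Cl2 at −78 °C brominates 15 at C8 to give (2R,3R)-2-[3,4-bis(benzyloxy)phenyl]-8-bromo-5,7-bis[(4-methylbenzyl)oxy]chroman-3-ol F4. DDQ and 2-ethoxyethanol give the 4β-ether (2R,3R,4S)-2-[3,4-bis(benzyloxy)phenyl]-8-bromo-4-(2-ethoxyethoxy)-5,7-bis[(4-methylbenzyl)oxy]chroman-3-ol F5. BF3·OEt2 in CH2Cl2 at −78 °C couples it with 17 (1.2 equiv) to the bromo-capped protected dimer benzyl 2-{(2R,3R,4S)-2-[3,4-bis(benzyloxy)phenyl]-8-{(2R,3R,4S)-2-[3,4-bis(benzyloxy)phenyl]-8-bromo-3-hydroxy-5,7-bis[(4-methylbenzyl)oxy]chroman-4-yl}-3-hydroxy-5,7-bis[(4-methylbenzyl)oxy]chroman-4-yl}acetate F6 (same geometry as 18; the upper C4 descriptor changes only because of Br). Hydrogenolysis over Pd(OH)2/C with Et3N removes the bromine together with all benzyl-type groups and gives 19.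

**Further compounds**
F1 | step 8 | rac-2-{3,5-bis[(4-methylbenzyl)oxy]phenoxy}-2-[3,4-bis(benzyloxy)phenyl]acetyl chloride | ClC(=O)C(Oc1cc(OCc2ccc(C)cc2)cc(OCc2ccc(C)cc2)c1)c1ccc(OCc2ccccc2)c(OCc2ccccc2)c1
F2 | step 8 | rac-3-{3,5-bis[(4-methylbenzyl)oxy]phenoxy}-3-[3,4-bis(benzyloxy)phenyl]-1-diazopropan-2-one | [N-]=[N+]=CC(=O)C(Oc1cc(OCc2ccc(C)cc2)cc(OCc2ccc(C)cc2)c1)c1ccc(OCc2ccccc2)c(OCc2ccccc2)c1
F3 | step 9 | (2S,3S)-2-[3,4-bis(benzyloxy)phenyl]-5,7-bis[(4-methylbenzyl)oxy]chroman-3-ol | C1c2c(OCc3ccc(C)cc3)cc(OCc3ccc(C)cc3)cc2O[C@@H](c2ccc(OCc3ccccc3)c(OCc3ccccc3)c2)[C@H]1O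
F4 | step 12 | (2R,3R)-2-[3,4-bis(benzyloxy)phenyl]-8-bromo-5,7-bis[(4-methylbenzyl)oxy]chroman-3-ol | C1c2c(OCc3ccc(C)cc3)cc(OCc3ccc(C)cc3)c(Br)c2O[C@H](c2ccc(OCc3ccccc3)c(OCc3ccccc3)c2)[C@@H]1O
F5 | step 12 | (2R,3R,4S)-2-[3,4-bis(benzyloxy)phenyl]-8-bromo-4-(2-ethoxyethoxy)-5,7-bis[(4-methylbenzyl)oxy]chroman-3-ol | CCOCCO[C@H]1c2c(OCc3ccc(C)cc3)cc(OCc3ccc(C)cc3)c(Br)c2O[C@H](c2ccc(OCc3ccccc3)c(OCc3ccccc3)c2)[C@@H]1O
F6 | step 12 | benzyl 2-{(2R,3R,4S)-2-[3,4-bis(benzyloxy)phenyl]-8-{(2R,3R,4S)-2-[3,4-bis(benzyloxy)phenyl]-8-bromo-3-hydroxy-5,7-bis[(4-methylbenzyl)oxy]chroman-4-yl}-3-hydroxy-5,7-bis[(4-methylbenzyl)oxy]chroman-4-yl}acetate | O=C(OCc1ccccc1)C[C@H]1c2c(OCc3ccc(C)cc3)cc(OCc3ccc(C)cc3)c([C@H]3c4c(OCc5ccc(C)cc5)cc(OCc5ccc(C)cc5)c(Br)c4O[C@H](c4ccc(OCc5ccccc5)c(OCc5ccccc5)c4)[C@@H]3O)c2O[C@H](c2ccc(OCc3ccccc3)c(OCc3ccccc3)c2)[C@@H]1O
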